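## Analysis of the target

Broussoflavonol F (24) is a flavonol: ring A is fused to the pyranone ring C as a chromen-4-one, and ring B, a 4-hydroxyphenyl group, sits on C2. Hydroxyl groups stand on C3, C5, C7 and C4', and two prenyl (3-methylbut-2-enyl) groups stand on C8 of ring A and C3' of ring B. There is no stereocenter and no alkene geometry to set, so the problem is purely one of constitution.

The sensitive groups are the two prenyl alkenes and the electron-rich polyphenol. The alkenes are hydrogenated, epoxidised and, under acid, cyclised onto the neighbouring 7-OH or 4'-OH to dimethylchromans; this rules out hydrogenolysis, peracids and strong acids late in the route.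

The difficulty is regiochemical. C8 must be told apart from C6, C3' must be alkylated ortho to O4', and O3 must be present at the flavone oxidation level without an oxidation that would touch the prenyl groups.

The strategy rests on ring B. C1' carries the chromone, C4' (para) the oxygen, C3' the prenyl group, and C2', C5' and C6' carry hydrogen. This pattern arises when a four-carbon 1-methoxy-2-prenyl-3-siloxydiene (future C2', C3', C4', C5') adds to a terminal alkyne on C2 of the chromone (future C1' and C6') and the methoxy group is then lost.

## Retrosynthetic reasoning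

**Protecting groups (24 ⇒ 23 ⇒ 22).** The last bonds cut are O–protecting-group bonds. 24 is traced to 23, which carries methoxymethyl (MOM) ethers on O3, O5 and O7, and 23 to the O4' silyl ether 22. Acetal and silyl ethers are chosen because mild protic cleavage and fluoride both leave the prenyl alkenes alone. Two separate deprotections keep each one mild.

**Ring B (22 ⇒ 14 + 20).** C1'–C2' and C5'–C6' are cut together, which opens ring B into the 2-ethynylchromone 14 and the siloxydiene 20. Cutting here, and not at C2–C1' or inside ring C, places the ring B prenyl group by the constitution of an acyclic diene and not by C-alkylation of a phenol. It also delivers the arene at the right oxidation level, because adduct 21 aromatizes by elimination and not by oxidation. The forward reaction must join the CH2 terminus of 20 to the terminal alkyne carbon of 14 and must not involve the C2=C3 bond of the chromone.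

**Alkyne (14 ⇒ 12 + 13; 12 ⇒ 11 ⇒ 10).** The triple bond is cut between its two carbons. The inner carbon is the formyl carbon of aldehyde 12 and the outer one comes from the diazophosphonate 13. The aldehyde is reached from ester 10 through alcohol 11, because stepwise reduction and re-oxidation is safer next to the pyranone than a partial ester reduction.

**Ring C (10 ⇒ 6 + 7).** O1–C2 and C2–C3 are cut. The oxalate 7 supplies C2 and the ester carbon, and the ω-oxygenated o-hydroxyacetophenone 6 supplies C3 with its oxygen, C4 and ring A. Because O3 is already on the α-carbon of 6, the chromone is formed directly as the protected flavonol-type enol ether and no later C3 oxidation is needed. The forward reaction is a crossed Claisen condensation to 8, hemiketal closure to 9 and dehydration under conditions the MOM groups survive.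

**α-Oxygen (6 ⇒ 5 ⇒ 4).** The C–O bond at the ketone α-carbon is cut. The oxygen is introduced by electrophilic hydroxylation of the enolate of 4, with a reagent that attacks an enolate far faster than a trisubstituted alkene, and is then capped as a MOM ether.

**Ring A substitution (4 ⇒ 3 ⇒ 1 + 2).** The aryl–CH2 bond of the ring A prenyl group is cut back to the symmetric triol 1 and prenyl bromide 2. In 1 the two free ring carbons are equivalent, so mono-C-prenylation gives a single isomer 3. In 3 the hydroxyl flanked by acetyl and prenyl is the most hindered and stays free when the other two are protected. That hydroxyl later becomes O1, which fixes the prenyl group at C8 and not C6.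

**Diene (20 ⇒ 19 ⇒ 18 ⇒ 16 + 17 ⇒ 15).** The silyl dienol ether 20 is the enol silane of the β-methoxy enone 19, formed at its only enolizable position. 19 comes from β-keto acetal 18 by elimination. The C–C bond between the acetal carbon and the α-carbon of 18 is cut to orthoformate 17 and the more substituted enol silane 16 of ketone 15. 15 already contains the prenyl chain on the carbon that becomes C3'.

## Alternatives that were turned down

**Alternative 1:** Both aryl–prenyl bonds (C8–CH2 and C3'–CH2) are disconnected to allyl aryl ethers on a preformed flavonol, the bis-ether A2 (5-O-prenyl, 4'-O-1,1-dimethylallyl).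
- Forward key step: heating A2 with a lanthanide Lewis acid and a mild base moves the O5 group to C8 by a Claisen shift to C6 followed by a Cope shift. The O4' group moves to C3' by an ortho-Claisen shift with allyl inversion. The product is A1.
- For it: the flavonol skeleton is taken ready-made, both prenyl groups arrive in one operation with no oxidant, and the Claisen–Cope path to 8-prenylflavonoids is well established. On step count it is probably the shortest of all the routes.
- Against it: A2 needs two different allyl ethers placed selectively on four oxygens. One is on the chelated O5, and the other is a tertiary aryl ether that is normally made indirectly. The ring A shift must pass through two consecutive [3,3] steps and can stop at C6. The tertiary ether can ionise under the Lewis acid. Both rearrangements must succeed in the same flask.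
- Comparison: Alternative 1 wins on step economy. The chosen route offers positional certainty in its place, with C8 fixed by the symmetry of 1 and C3' by the constitution of 20, independent of migratory selectivity.

**Alternative 2:** Ring C is cut at C4–C4a, which leads to the aryl iodide A4 with a tethered methyl ester.
- Forward key step: iodine–lithium exchange with an alkyllithium at very low temperature gives an aryllithium that acylates itself on the ester and closes ring C as the trans-3-alkoxyflavanone A3.
- For it: the union is convergent, the iodine locks ring A regiochemistry, and the ring closure is a fast intramolecular acylation that does not depend on dienophile reactivity. On that last point it is stronger than the chosen key step.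
- Against it: A3 is at the flavanone level. Two stereocenters (C2, C3) are made only to be destroyed, and the dehydrogenation needed to reach the flavonol threatens two prenyl groups. The alkyllithium can attack the ester or metalate next to a MOM ether. The ester α-hydrogen lies β to an aryloxide leaving group, so elimination competes. A4 itself requires etherification of a di-ortho-substituted phenol at a benzylic carbon.
- Comparison: the chosen strategy reaches the flavone oxidation level directly, creates no stereocenter and needs no cryogenic organolithium chemistry on the full skeleton.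

**Alternative 3:** C3 is inserted as an ylide carbon between two ester carbonyls, cutting C3–C4 and C2=C3. The precursors are the silyl ester A6 of an O-aroylsalicylic acid and the alkoxymethylene ylide A7.
- Forward key step: A7 is C-acylated by the silyl ester, and the resulting acyl ylide olefinates the neighbouring aryl ester carbonyl intramolecularly to give the flavone A5.
- For it: it is highly convergent (two benzoic acids and one carbon) and arrives directly at the flavone level. O3 comes in as a 2-(trimethylsilyl)ethyl ether that fluoride removes, so its endgame is gentler on the prenyl groups than the acidic MOM cleavage used here.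
- Against it: a basic, non-stabilised alkoxy ylide must choose the silyl ester over the aryl ester in the same molecule, and ester olefination needs heat. Both acid components require ortho C-prenylation of phenols; for ring B this is the unselective step the chosen route avoids.
- Comparison: Alternative 3 is equal or better in convergence and endgame. The chosen strategy offers in its place a ring B whose substitution is fixed by construction from the acyclic ketone 15.

Key step: step 13

Assumption: compounds 1, 2, 7, 13, 15 and 17 are bought; the commercial acetophenone 1 is used as the entry to ring A because its acetyl group is already in place. Prenyl = 3-methylbut-2-enyl, MOM = methoxymethyl, TBS = tert-butyldimethylsilyl.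

## Route

**Ring A and the dienophile**

Step 1
Reactants: 1 2',4',6'-trihydroxyacetophenone; 2 prenyl bromide (1-bromo-3-methylbut-2-ene)
Product: 3 1-[2,4,6-trihydroxy-3-(3-methylbut-2-enyl)phenyl]ethanone
Conditions: DBU (1.0 equiv), 2 (0.8 equiv), THF, 0 °C → rt
Reagents that add atoms: none
Why: C-Alkylation of the ambident phloroglucinol-type phenolate by the allylic bromide; the two free ring carbons of 1 are equivalent, so only one mono-C-prenyl isomer can form, and a deficit of 2 limits double alkylation.

Step 2
Reactants: 3 1-[2,4,6-trihydroxy-3-(3-methylbut-2-enyl)phenyl]ethanone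
Product: 4 1-[2-hydroxy-4,6-bis(methoxymethoxy)-3-(3-methylbut-2-enyl)phenyl]ethanone
Conditions: MOMCl (2.3 equiv), i-Pr2NEt (3 equiv), CH2Cl2, 0 °C → rt
Reagents that add atoms: chloromethyl methyl ether (MOMCl), COCCl
Why: MOM ether formation (O-alkylation with an α-chloro ether); the para hydroxyl and the less hindered ortho hydroxyl react, while the hydroxyl between acetyl and prenyl, hydrogen-bonded to the ketone and flanked on both sides, should remain free.

Step 3
Reactants: 4 1-[2-hydroxy-4,6-bis(methoxymethoxy)-3-(3-methylbut-2-enyl)phenyl]ethanone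
Product: 5 2-hydroxy-1-[2-hydroxy-4,6-bis(methoxymethoxy)-3-(3-methylbut-2-enyl)phenyl]ethanone
Conditions: KN(SiMe3)2 (2.2 equiv), THF, −78 °C; trans-2-(phenylsulfonyl)-3-phenyloxaziridine (1.3 equiv), −78 °C; AcOH
Reagents that add atoms: 2-(phenylsulfonyl)-3-phenyloxaziridine, O=S(=O)(c1ccccc1)N1OC1c1ccccc1
Why: Davis oxidation of the potassium enolate (phenolate–enolate dianion); the N-sulfonyloxaziridine transfers oxygen to the enolate carbon at −78 °C far faster than to a trisubstituted alkene, so the prenyl group should be untouched, and the potassium counter-ion keeps the enolate from adding to the sulfonimine by-product.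

Step 4
Reactants: 5 2-hydroxy-1-[2-hydroxy-4,6-bis(methoxymethoxy)-3-(3-methylbut-2-enyl)phenyl]ethanone
Product: 6 1-[2-hydroxy-4,6-bis(methoxymethoxy)-3-(3-methylbut-2-enyl)phenyl]-2-(methoxymethoxy)ethanone
Conditions: MOMCl (1.3 equiv), i-Pr2NEt (2 equiv), CH2Cl2, 0 °C → rt
Reagents that add atoms: chloromethyl methyl ether (MOMCl), COCCl
Why: MOM protection of the primary alcohol; the chelated, doubly flanked phenol that did not react in step 2 should again stay free under these conditions.

Step 5
Reactants: 6 1-[2-hydroxy-4,6-bis(methoxymethoxy)-3-(3-methylbut-2-enyl)phenyl]-2-(methoxymethoxy)ethanone; 7 diethyl oxalate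
Product: 10 ethyl 3,5,7-tris(methoxymethoxy)-8-(3-methylbut-2-enyl)-4-oxo-4H-chromene-2-carboxylate, via diketo ester 8 (not isolated), via hemiketal 9 (not isolated)
Conditions: NaOEt (4 equiv), 7 (3 equiv), EtOH–THF, 0 → 50 °C; AcOH; crude product: SOCl2 (1.5 equiv), pyridine, CH2Cl2, 0 °C
Reagents that add atoms: none
Why: Crossed Claisen condensation of the ketone enolate with the non-enolizable oxalate (the classical chromone-2-carboxylate synthesis) gives 8, whose phenol adds to the α-keto ester carbonyl to form hemiketal 9. Dehydration through the chlorosulfite with pyridine (E1cB, the C3 hydrogen being α to the ketone) replaces the usual hot mineral acid and should spare the MOM ethers and the prenyl group.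

Step 6
Reactants: 10 ethyl 3,5,7-tris(methoxymethoxy)-8-(3-methylbut-2-enyl)-4-oxo-4H-chromene-2-carboxylate
Product: 11 2-(hydroxymethyl)-3,5,7-tris(methoxymethoxy)-8-(3-methylbut-2-enyl)chromen-4-one
Conditions: NaBH4 (1.5 equiv), MeOH–THF, 0 °C
Reagents that add atoms: none
Why: Hydride reduction of an activated ester; the ester on C2 of the pyranone is as electrophilic as an α-alkoxyacrylate and is reduced by NaBH4, whereas the C4 carbonyl is a vinylogous ester, further deactivated by the ring A and C3 oxygens, and should not react at 0 °C.

Step 7
Reactants: 11 2-(hydroxymethyl)-3,5,7-tris(methoxymethoxy)-8-(3-methylbut-2-enyl)chromen-4-one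
Product: 12 3,5,7-tris(methoxymethoxy)-8-(3-methylbut-2-enyl)-4-oxo-4H-chromene-2-carbaldehyde
Conditions: Dess–Martin periodinane (1.3 equiv), CH2Cl2, 0 °C → rt
Reagents that add atoms: none
Why: Dess–Martin oxidation of a primary allylic-type alcohol; the reagent does not attack alkenes or acetals, and the non-enolizable aldehyde is used without storage.

Step 8
Reactants: 12 3,5,7-tris(methoxymethoxy)-8-(3-methylbut-2-enyl)-4-oxo-4H-chromene-2-carbaldehyde; 13 dimethyl (1-diazo-2-oxopropyl)phosphonate
Product: 14 2-ethynyl-3,5,7-tris(methoxymethoxy)-8-(3-methylbut-2-enyl)chromen-4-one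
Conditions: 13 (1.5 equiv), K2CO3 (2 equiv), MeOH–THF, 0 °C → rt
Reagents that add atoms: none
Why: Seyferth–Gilbert homologation in the Ohira–Bestmann variant: methanolysis of 13 releases the diazomethylphosphonate anion, which olefinates the aldehyde, and loss of N2 with a 1,2-hydrogen shift gives the terminal alkyne. The aldehyde is non-enolizable and electron-poor, the favourable case for this reaction, and the short reaction at low temperature limits attack of methoxide on the pyranone.

**The diene**

Step 9
Reactants: 15 6-methylhept-5-en-2-one
Product: 16 (Z)-trimethyl[(6-methylhepta-2,5-dien-2-yl)oxy]silane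
Conditions: TMSCl (1.2 equiv), NaI (1.2 equiv), Et3N (1.5 equiv), MeCN, rt
Reagents that add atoms: chlorotrimethylsilane, C[Si](C)(C)Cl
Why: Silyl enol ether formation under equilibrating conditions (iodotrimethylsilane formed in the flask with a tertiary amine), which with methyl alkyl ketones favours the more substituted, internal enol silane; the minor terminal isomer leads to a separable product in step 10.

Step 10
Reactants: 16 (Z)-trimethyl[(6-methylhepta-2,5-dien-2-yl)oxy]silane; 17 trimethyl orthoformate
Product: 18 3-(dimethoxymethyl)-6-methylhept-5-en-2-one (racemic)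
Conditions: 17 (1.3 equiv), TMSOTf (5 mol %), CH2Cl2, −78 °C
Reagents that add atoms: none
Why: Mukaiyama-type addition of an enol silane to the dimethoxycarbenium ion generated from the orthoester by catalytic silyl triflate; the enol silane is far more nucleophilic than the trisubstituted alkene, so C–C bond formation should occur only at the α-carbon that already carries the prenyl chain.

Step 11
Reactants: 18 3-(dimethoxymethyl)-6-methylhept-5-en-2-one
Product: 19 (3E)-3-(methoxymethylidene)-6-methylhept-5-en-2-one
Conditions: DBU (0.2 equiv), toluene, reflux, MeOH removed (5 Å molecular sieves in a Soxhlet)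
Reagents that add atoms: none
Why: E1cB elimination of methanol from a β-keto acetal to the vinylogous ester, driven by removal of methanol; the equilibrating basic conditions should give mainly the E isomer (methoxy anti to acetyl), which is the geometry the diene needs.

Step 12
Reactants: 19 (3E)-3-(methoxymethylidene)-6-methylhept-5-en-2-one
Product: 20 tert-butyl{[(3E)-4-methoxy-3-(3-methylbut-2-enyl)buta-1,3-dien-2-yl]oxy}dimethylsilane
Conditions: TBSOTf (1.2 equiv), Et3N (2 equiv), Et2O, 0 °C → rt
Reagents that add atoms: tert-butyldimethylsilyl trifluoromethanesulfonate, CC(C)(C)[Si](C)(C)OS(=O)(=O)C(F)(F)F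
Why: Soft enolization and O-silylation of a β-alkoxy enone, the standard entry to 1-alkoxy-3-siloxybutadienes; the methyl group is the only position that can enolize, so a single cross-conjugated dienol ether is expected and the enol ether geometry is retained.

**Union and end game**

Step 13
Reactants: 14 2-ethynyl-3,5,7-tris(methoxymethoxy)-8-(3-methylbut-2-enyl)chromen-4-one; 20 tert-butyl{[(3E)-4-methoxy-3-(3-methylbut-2-enyl)buta-1,3-dien-2-yl]oxy}dimethylsilane
Product: 22 4'-(tert-butyldimethylsiloxy)-3,5,7-tris(methoxymethoxy)-8,3'-bis(3-methylbut-2-enyl)flavone, via cyclohexadiene adduct 21 (not isolated)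
Conditions: 20 (3 equiv), BHT (cat.), toluene, 120 °C (sealed tube); then PPTS (cat.), rt
Reagents that add atoms: none
Why: Thermal Diels–Alder reaction of a 1-methoxy-3-siloxydiene with an acceptor-substituted alkyne followed by aromatizing loss of methanol, the established route from such dienes and conjugated alkynes to para-oxygenated arenes, applied here to an ynenone dienophile. The alkyne of 14 is conjugated through C2=C3 to the C4 carbonyl, so its terminal CH is the electrophilic end; the CH2 terminus of 20, made the nucleophilic end by the cooperating methoxy and siloxy donors, bonds there in a concerted but asynchronous [4+2] transition state while the methoxy-bearing terminus closes onto the inner alkyne carbon. Ring B is thus closed by intermolecular cycloaddition, with C5'–C6' and C1'–C2' formed in one step. Adduct 21 has one stereocenter (the methoxy carbon, formed racemic), which disappears when the allylic methoxy group ionises with help from the silyl enol ether and the C5' proton is lost, so no stereocontrol and no oxidant are needed. The step needs regioselectivity (siloxy carbon para to the chromone, prenyl carbon at C3') and chemoselectivity; the first follows from the matched polarisation of the two partners, the second from the fact that the only other π-bonds are the tetrasubstituted, donor-substituted C2=C3 bond and the unactivated prenyl alkenes. The TBS group lets the diene survive prolonged heating and leaves O4' protected in the product.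

Step 14
Reactants: 22 4'-(tert-butyldimethylsiloxy)-3,5,7-tris(methoxymethoxy)-8,3'-bis(3-methylbut-2-enyl)flavone
Product: 23 4'-hydroxy-3,5,7-tris(methoxymethoxy)-8,3'-bis(3-methylbut-2-enyl)flavone
Conditions: TBAF (1.1 equiv), AcOH (1.1 equiv), THF, 0 °C
Reagents that add atoms: none
Why: Fluoride-mediated cleavage of an aryl silyl ether; the phenolate para to the chromone is a good leaving group on silicon, and buffering with acetic acid keeps the medium from becoming basic enough to open the pyranone.

Step 15
Reactants: 23 4'-hydroxy-3,5,7-tris(methoxymethoxy)-8,3'-bis(3-methylbut-2-enyl)flavone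
Product: 24 Broussoflavonol F (3,5,7,4'-tetrahydroxy-8,3'-bis(3-methylbut-2-enyl)flavone)
Conditions: 3 M aq. HCl–MeOH (1:5), 40 °C
Reagents that add atoms: none
Why: Acid-catalysed methanolysis of the three MOM acetals; dilute acid in methanol at mild temperature cleaves aryl and enol MOM ethers faster than it protonates a trisubstituted alkene, which is why this is the usual way to unmask prenylated polyphenols, and the reaction is stopped as soon as the last acetal is gone.

## Compound list

1 | 2',4',6'-trihydroxyacetophenone | CC(=O)c1c(O)cc(O)cc1O | starting material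
2 | prenyl bromide (1-bromo-3-methylbut-2-ene) | CC(C)=CCBr | starting material
3 | 1-[2,4,6-trihydroxy-3-(3-methylbut-2-enyl)phenyl]ethanone | CC(=O)c1c(O)cc(O)c(CC=C(C)C)c1O | intermediate
4 | 1-[2-hydroxy-4,6-bis(methoxymethoxy)-3-(3-methylbut-2-enyl)phenyl]ethanone | CC(=O)c1c(OCOC)cc(OCOC)c(CC=C(C)C)c1O | intermediate
5 | 2-hydroxy-1-[2-hydroxy-4,6-bis(methoxymethoxy)-3-(3-methylbut-2-enyl)phenyl]ethanone | OCC(=O)c1c(OCOC)cc(OCOC)c(CC=C(C)C)c1O | intermediate
6 | 1-[2-hydroxy-4,6-bis(methoxymethoxy)-3-(3-methylbut-2-enyl)phenyl]-2-(methoxymethoxy)ethanone | COCOCC(=O)c1c(OCOC)cc(OCOC)c(CC=C(C)C)c1O | intermediate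
7 | diethyl oxalate | CCOC(=O)C(=O)OCC | starting material
8 | ethyl 4-[2-hydroxy-4,6-bis(methoxymethoxy)-3-(3-methylbut-2-enyl)phenyl]-3-(methoxymethoxy)-2,4-dioxobutanoate (racemic, not isolated) | CCOC(=O)C(=O)C(OCOC)C(=O)c1c(OCOC)cc(OCOC)c(CC=C(C)C)c1O | intermediate
9 | ethyl 2-hydroxy-3,5,7-tris(methoxymethoxy)-8-(3-methylbut-2-enyl)-4-oxochromane-2-carboxylate (mixture of racemic diastereomers, not isolated) | CCOC(=O)C1(O)Oc2c(CC=C(C)C)c(OCOC)cc(OCOC)c2C(=O)C1OCOC | intermediate
10 | ethyl 3,5,7-tris(methoxymethoxy)-8-(3-methylbut-2-enyl)-4-oxo-4H-chromene-2-carboxylate | CCOC(=O)c1oc2c(CC=C(C)C)c(OCOC)cc(OCOC)c2c(=O)c1OCOC | intermediate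
11 | 2-(hydroxymethyl)-3,5,7-tris(methoxymethoxy)-8-(3-methylbut-2-enyl)chromen-4-one | OCc1oc2c(CC=C(C)C)c(OCOC)cc(OCOC)c2c(=O)c1OCOC | intermediate
12 | 3,5,7-tris(methoxymethoxy)-8-(3-methylbut-2-enyl)-4-oxo-4H-chromene-2-carbaldehyde | O=Cc1oc2c(CC=C(C)C)c(OCOC)cc(OCOC)c2c(=O)c1OCOC | intermediate
13 | dimethyl (1-diazo-2-oxopropyl)phosphonate | COP(=O)(OC)C(=[N+]=[N-])C(C)=O | starting material
14 | 2-ethynyl-3,5,7-tris(methoxymethoxy)-8-(3-methylbut-2-enyl)chromen-4-one | C#Cc1oc2c(CC=C(C)C)c(OCOC)cc(OCOC)c2c(=O)c1OCOC | intermediate
15 | 6-methylhept-5-en-2-one | CC(=O)CCC=C(C)C | starting material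
16 | (Z)-trimethyl[(6-methylhepta-2,5-dien-2-yl)oxy]silane | C/C(O[Si](C)(C)C)=C/CC=C(C)C | intermediate
17 | trimethyl orthoformate | COC(OC)OC | starting material
18 | 3-(dimethoxymethyl)-6-methylhept-5-en-2-one (racemic) | COC(OC)C(CC=C(C)C)C(C)=O | intermediate
19 | (3E)-3-(methoxymethylidene)-6-methylhept-5-en-2-one | CO/C=C(/C(C)=O)CC=C(C)C | intermediate
20 | tert-butyl{[(3E)-4-methoxy-3-(3-methylbut-2-enyl)buta-1,3-dien-2-yl]oxy}dimethylsilane | CO/C=C(/C(=C)O[Si](C)(C)C(C)(C)C)CC=C(C)C | intermediate
21 | 2-[4-(tert-butyldimethylsiloxy)-6-methoxy-5-(3-methylbut-2-enyl)cyclohexa-1,4-dien-1-yl]-3,5,7-tris(methoxymethoxy)-8-(3-methylbut-2-enyl)chromen-4-one (racemic, not isolated) | COC1C(CC=C(C)C)=C(O[Si](C)(C)C(C)(C)C)CC=C1c1oc2c(CC=C(C)C)c(OCOC)cc(OCOC)c2c(=O)c1OCOC | intermediate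
22 | 4'-(tert-butyldimethylsiloxy)-3,5,7-tris(methoxymethoxy)-8,3'-bis(3-methylbut-2-enyl)flavone | CC(C)=CCc1cc(-c2oc3c(CC=C(C)C)c(OCOC)cc(OCOC)c3c(=O)c2OCOC)ccc1O[Si](C)(C)C(C)(C)C | intermediate
23 | 4'-hydroxy-3,5,7-tris(methoxymethoxy)-8,3'-bis(3-methylbut-2-enyl)flavone | CC(C)=CCc1cc(-c2oc3c(CC=C(C)C)c(OCOC)cc(OCOC)c3c(=O)c2OCOC)ccc1O | intermediate
24 | Broussoflavonol F | CC(C)=CCc1cc(-c2oc3c(CC=C(C)C)c(O)cc(O)c3c(=O)c2O)ccc1O | target

## Step count and least certain steps

Total step count: 15. Longest linear sequence: 11 steps (1 → 24 through steps 1–8 and 13–15). The diene arm 15 → 20 takes 4 steps (steps 9–12).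

**Step 13 (key step).** The alkyne of 14 is activated only vinylogously, and the C3 oxygen donates into the same π-system. The cycloaddition may therefore be slower than thermal degradation or adventitious hydrolysis of the diene. A stepwise conjugate addition with silyl transfer could also give an open-chain adduct that does not close.

Fallback, setting out from 6 and 2 and coming back at 24, with ring B attached as a finished aroyl unit:
- The sodium phenolate of commercial methyl 4-hydroxybenzoate (NaH, toluene) is C-alkylated ortho to oxygen by 2 to give methyl 4-hydroxy-3-(3-methylbut-2-enyl)benzoate F1.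
- MOMCl and i-Pr2NEt give methyl 4-(methoxymethoxy)-3-(3-methylbut-2-enyl)benzoate F2, and LiOH in aqueous THF gives 4-(methoxymethoxy)-3-(3-methylbut-2-enyl)benzoic acid F3.
- F3 is esterified with the phenol of 6 (carbodiimide, DMAP) to 2-[(methoxymethoxy)acetyl]-3,5-bis(methoxymethoxy)-6-(3-methylbut-2-enyl)phenyl 4-(methoxymethoxy)-3-(3-methylbut-2-enyl)benzoate F4.
- LiN(SiMe3)2 in THF (−78 → 0 °C) effects the Baker–Venkataraman acyl shift to 1-[2-hydroxy-4,6-bis(methoxymethoxy)-3-(3-methylbut-2-enyl)phenyl]-2-(methoxymethoxy)-3-[4-(methoxymethoxy)-3-(3-methylbut-2-enyl)phenyl]propane-1,3-dione F5.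
- Cyclodehydration as in step 5 (SOCl2, pyridine) gives 3,5,7,4'-tetrakis(methoxymethoxy)-8,3'-bis(3-methylbut-2-enyl)flavone F6, and the methanolysis of step 15 returns to 24.

**Step 3.** The enolate may add to the sulfonimine by-product, or the electron-rich phenolate ring may be oxidised, so that hydroxylation of the dianion stays incomplete.

Fallback, setting out from 2 (with commercial phloroglucinol and cyanomethyl benzoate) and coming back at 6, with the α-oxygen carried in by the acyl group:
- Hoesch acylation (ZnCl2, HCl gas, Et2O, 0 °C; then hot water) gives 2-oxo-2-(2,4,6-trihydroxyphenyl)ethyl benzoate F7.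
- K2CO3 in MeOH gives 2-hydroxy-1-(2,4,6-trihydroxyphenyl)ethanone F8.
- C-Prenylation with 2 as in step 1 gives 2-hydroxy-1-[2,4,6-trihydroxy-3-(3-methylbut-2-enyl)phenyl]ethanone F9.
- MOMCl (3.3 equiv) with i-Pr2NEt protects the primary alcohol and the two less hindered phenols and gives 6.

**Step 5.** The Claisen condensation at the hindered α-alkoxy carbon may stall or reverse, and the dehydration of 9 may fail or cost a MOM group (most likely the one on O5).

Fallback, setting out from 6 and coming back at 12, which skips steps 5–7 by forming the pyranone first and adding the C2 carbon afterwards: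
- Dimethylformamide dimethyl acetal (toluene, 90 °C) gives (2Z)-3-(dimethylamino)-1-[2-hydroxy-4,6-bis(methoxymethoxy)-3-(3-methylbut-2-enyl)phenyl]-2-(methoxymethoxy)prop-2-en-1-one F10.
- Cyclization with loss of dimethylamine (silica gel or a trace of AcOH) gives 3,5,7-tris(methoxymethoxy)-8-(3-methylbut-2-enyl)chromen-4-one F11.
- Lithiation at C2, between the ring oxygen and the C3 acetal, with lithium 2,2,6,6-tetramethylpiperidide (THF, −78 °C) and quenching with DMF gives 12.

**Step 8.** Methoxide may add to C2 of the electron-poor pyranone and open it, or methanol may add to the newly formed ynenone.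

Fallback, setting out from 12 and coming back at 14, by olefination and elimination without alkoxide:
- Stork–Zhao olefination ((iodomethyl)triphenylphosphonium iodide, NaN(SiMe3)2, THF, −78 °C) gives 2-[(Z)-2-iodoethenyl]-3,5,7-tris(methoxymethoxy)-8-(3-methylbut-2-enyl)chromen-4-one F12.
- Anti-dehydroiodination with TBAF in DMF gives 14.

## Further compounds

F1 | step 13 | methyl 4-hydroxy-3-(3-methylbut-2-enyl)benzoate | COC(=O)c1ccc(O)c(CC=C(C)C)c1
F2 | step 13 | methyl 4-(methoxymethoxy)-3-(3-methylbut-2-enyl)benzoate | COCOc1ccc(C(=O)OC)cc1CC=C(C)C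
F3 | step 13 | 4-(methoxymethoxy)-3-(3-methylbut-2-enyl)benzoic acid | COCOc1ccc(C(=O)O)cc1CC=C(C)C
F4 | step 13 | 2-[(methoxymethoxy)acetyl]-3,5-bis(methoxymethoxy)-6-(3-methylbut-2-enyl)phenyl 4-(methoxymethoxy)-3-(3-methylbut-2-enyl)benzoate | COCOCC(=O)c1c(OCOC)cc(OCOC)c(CC=C(C)C)c1OC(=O)c1ccc(OCOC)c(CC=C(C)C)c1
F5 | step 13 | 1-[2-hydroxy-4,6-bis(methoxymethoxy)-3-(3-methylbut-2-enyl)phenyl]-2-(methoxymethoxy)-3-[4-(methoxymethoxy)-3-(3-methylbut-2-enyl)phenyl]propane-1,3-dione (racemic) | COCOC(C(=O)c1ccc(OCOC)c(CC=C(C)C)c1)C(=O)c1c(OCOC)cc(OCOC)c(CC=C(C)C)c1O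
F6 | step 13 | 3,5,7,4'-tetrakis(methoxymethoxy)-8,3'-bis(3-methylbut-2-enyl)flavone | CC(C)=CCc1cc(-c2oc3c(CC=C(C)C)c(OCOC)cc(OCOC)c3c(=O)c2OCOC)ccc1OCOC
F7 | step 3 | 2-oxo-2-(2,4,6-trihydroxyphenyl)ethyl benzoate | O=C(COC(=O)c1ccccc1)c1c(O)cc(O)cc1O
F8 | step 3 | 2-hydroxy-1-(2,4,6-trihydroxyphenyl)ethanone | OCC(=O)c1c(O)cc(O)cc1O
F9 | step 3 | 2-hydroxy-1-[2,4,6-trihydroxy-3-(3-methylbut-2-enyl)phenyl]ethanone | OCC(=O)c1c(O)cc(O)c(CC=C(C)C)c1O
F10 | step 5 | (2Z)-3-(dimethylamino)-1-[2-hydroxy-4,6-bis(methoxymethoxy)-3-(3-methylbut-2-enyl)phenyl]-2-(methoxymethoxy)prop-2-en-1-one | CN(C)/C=C(\OCOC)C(=O)c1c(OCOC)cc(OCOC)c(CC=C(C)C)c1O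
F11 | step 5 | 3,5,7-tris(methoxymethoxy)-8-(3-methylbut-2-enyl)chromen-4-one | COCOc1coc2c(CC=C(C)C)c(OCOC)cc(OCOC)c2c1=O
F12 | step 8 | 2-[(Z)-2-iodoethenyl]-3,5,7-tris(methoxymethoxy)-8-(3-methylbut-2-enyl)chromen-4-one | I/C=C\c1oc2c(CC=C(C)C)c(OCOC)cc(OCOC)c2c(=O)c1OCOC
A1 | alternative 1 | 5,4'-dihydroxy-3,7-bis(methoxymethoxy)-8,3'-bis(3-methylbut-2-enyl)flavone | CC(C)=CCc1cc(-c2oc3c(CC=C(C)C)c(OCOC)cc(O)c3c(=O)c2OCOC)ccc1O
A2 | alternative 1 | 3,7-bis(methoxymethoxy)-5-(3-methylbut-2-enyloxy)-4'-(2-methylbut-3-en-2-yloxy)flavone | C=CC(C)(C)Oc1ccc(-c2oc3cc(OCOC)cc(OCC=C(C)C)c3c(=O)c2OCOC)cc1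
A3 | alternative 2 | trans-3,5,7,4'-tetrakis(methoxymethoxy)-8,3'-bis(3-methylbut-2-enyl)flavanone (racemic, one enantiomer drawn) | O=C1[C@@H](OCOC)[C@H](c2ccc(OCOC)c(CC=C(C)C)c2)Oc2c(CC=C(C)C)c(OCOC)cc(OCOC)c12
A4 | alternative 2 | methyl 3-[2-iodo-3,5-bis(methoxymethoxy)-6-(3-methylbut-2-enyl)phenoxy]-2-(methoxymethoxy)-3-[4-(methoxymethoxy)-3-(3-methylbut-2-enyl)phenyl]propanoate (racemic, relative configuration as in A3, one enantiomer drawn) | COC(=O)[C@@H](OCOC)[C@H](c1ccc(OCOC)c(CC=C(C)C)c1)Oc1c(CC=C(C)C)c(OCOC)cc(OCOC)c1I
A5 | alternative 3 | 5,7,4'-tris(methoxymethoxy)-3-[2-(trimethylsilyl)ethoxy]-8,3'-bis(3-methylbut-2-enyl)flavone | CC(C)=CCc1cc(-c2oc3c(CC=C(C)C)c(OCOC)cc(OCOC)c3c(=O)c2OCC[Si](C)(C)C)ccc1OCOC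
A6 | alternative 3 | tert-butyldimethylsilyl 2-{[4-(methoxymethoxy)-3-(3-methylbut-2-enyl)benzoyl]oxy}-4,6-bis(methoxymethoxy)-3-(3-methylbut-2-enyl)benzoate | CC(C)=CCc1cc(C(=O)Oc2c(CC=C(C)C)c(OCOC)cc(OCOC)c2C(=O)O[Si](C)(C)C(C)(C)C)ccc1OCOC
A7 | alternative 3 | {[2-(trimethylsilyl)ethoxy]methylidene}triphenylphosphorane | C[Si](C)(C)CCOC=P(c1ccccc1)(c1ccccc1)c1ccccc1
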